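A one-step picture, with free monomer passing steadily into chains, fails on the maple run: the readings stand at 10.8% after 5.00 min and at 11.1% after 10.0 min, and the birch run ends alike at 10.7%.

| setting | maple | birch | grey | violet |
|---|---|---|---|---|
| free monomer | 1.6 M | 2.3 M | 2.0 M | 1.2 M |
| transfer agent | 0.060 M | 0.060 M | 0.0600 M | 0.0600 M |
| initiator | 10 mM | 10 mM | 10 mM | 10 mM |
| remark | run made earlier | run made earlier |  |  |
| time |  |  | 10 min | 10 min |

| maple: time / min | maple: monomer in chains / % | birch: time / min | birch: monomer in chains / % |
|---|---|---|---|
| 0.667 | 2.8 | 0.833 | 4.6 |
| 2.00 | 8.6 | 1.33 | 6.8 |
| 4.00 | 9.9 | 2.00 | 8.7 |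
| 5.00 | 10.8 | 4.00 | 10.2 |
| 8.00 | 11.5 | 6.00 | 11.0 |
| 10.0 | 11.1 | 10.0 | 10.7 |

(standard deviation of a reading: 0.5 percentage points)

- the average divides the monomer in chains by the number of chains begun, living and dead together
- the earlier runs do not show the number of chains; that part of a forecast is a guess

1. which of the two ends with the longer chains by the average number of monomer units in a chain (chains begun, living or dead) ("neither" if they lie within 10%) (grey / violet / neither)
2. average number of monomer units in a chain (chains begun, living or dead) at the end, grey
3. average number of monomer units in a chain (chains begun, living or dead) at the end, violet

In slow motion, the first readings put 2.8% of the charge in chains after 0.667 min in maple and 4.6% after 0.833 min in birch, and at 2.00 min the readings are 8.6% in maple and 8.7% in birch, each with a scatter of 0.5 percentage points. In the middle the curves bend, and at the end they lie flat with a plateau fraction, read from the last two readings of each run, of 11.1%, while about 88.9% of the charge stays free.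

My own reckoning assumes that each initiator starts one chain and that one transfer agent closes it without starting another. The first answer is then that chains begun equal the initiator charge. Put back in, this means a fraction 16.7% of the transfer agent is used by the end. If the same ends take both monomer and transfer agent, each first order, the logarithms of the fractions left keep a constant ratio, a selectivity factor read here as 0.644. It gives the plateau fraction from the fraction of transfer agent used, and that fraction does not depend on the monomer charge. Length is then plateau fraction times monomer charge over initiator charge: 22.1 for grey and 13.3 for violet.

The forecast, with the words “Chain number is the guess”, counts about 17 mM of chains where this reckoning counts 10 mM. It names grey as longer, with 13 (6 to 28) for grey and 8 (3.6 to 17) for violet.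

The flask gives grey as longer, with 22.1 for grey and 13.6 for violet.

    initiator + monomer in chains → spent initiator (k = 0.00250 M⁻¹ s⁻¹)
    free monomer + initiator → living end + monomer in chains (k = 0.0140 M⁻¹ s⁻¹)
    free monomer + living end → monomer in chains + living end, rate k3*[living end]*[free monomer] (k = 0.270 M⁻¹ s⁻¹)
    living end + transfer agent → dead chain (kL = 0.440 M⁻¹ s⁻¹)

Grey ends with 0.00995 M of dead chain and 83.4% of its transfer agent left, and 0.644 on that remainder gives 11.0% of the charge in chains, where grey holds 11.0%. The neighbour is grey with 0.040 M of initiator. One chain per initiator uses 66.7% of its transfer agent, so 0.644 gives a fraction 50.7% in chains and a length of 25.4. That neighbour ends with 35% of its transfer agent left, 48.5% of the charge in chains, and a length of 24.8.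

The runs were computed with made-up constants, noise included.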